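**Strategy.** Ring B is disconnected at C4a–C4 and C2–C3 (decalin numbering), so that its bare C3–C4 ethano unit becomes a dienophile. A Diels–Alder reaction of a 2-methyl-5,6-disubstituted cyclohexa-1,3-diene with phenyl vinyl sulfone (an ethylene equivalent) forms both bonds and a bicyclo[2.2.2]octene. The etheno bridge is not in the target. It locks the contra-thermodynamic cis relation of the C4a–C5 and C2–CH3 bonds, steers the C1 methylation, and is then ozonolysed to the C5 acetyl and C2 formyl (later methyl) carbons. The diene comes from ethyl 2-methyl-4-oxocyclohex-2-enecarboxylate. Ring A is closed last by an intramolecular Negishi coupling that creates the exocyclic methylene.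

Key step: step 6

Remark on the chemistry: 1 is bought as the racemate, so compounds 4 to 7 are racemic (each SMILES shows both enantiomers, joined by a dot); the two series are parted in step 4.

Step 1
Reactants: 1 ethyl 2-methyl-4-oxocyclohex-2-ene-1-carboxylate (racemic); 2 (3-bromopropoxy)(tert-butyl)dimethylsilane
Product: 5 racemic ethyl (1S*,2S*)-2-[3-(tert-butyldimethylsilyloxy)propyl]-2-methyl-4-(trifluoromethylsulfonyloxy)cyclohex-3-ene-1-carboxylate, via Grignard reagent 3 (not isolated), via magnesium enolate 4 (not isolated)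
Conditions: 2, Mg, THF, 40 °C; CuBr·SMe2 (0.5 equiv), −40 °C; 1 added slowly, −78 °C; then N-(5-chloropyridin-2-yl)bis(trifluoromethanesulfonimide), −78 → 20 °C
Reagents that add atoms: N-(5-chloropyridin-2-yl)bis(trifluoromethanesulfonimide), O=S(=O)(N(c1ccc(Cl)cn1)S(=O)(=O)C(F)(F)F)C(F)(F)F
Why: Organocuprate conjugate addition to the β-methyl enone should bring the alkyl group in anti to the neighbouring C1 ester, creating the quaternary centre with the side chain trans to the ester, and the regiospecific enolate is O-triflated before it can equilibrate.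

Step 2
Reactants: 5 racemic enol triflate
Product: 6 racemic ethyl (1S*,2S*)-2-[3-(tert-butyldimethylsilyloxy)propyl]-2,4-dimethylcyclohex-3-ene-1-carboxylate
Conditions: MeZnCl, Pd(PPh3)4 (cat.), THF, 50 °C
Reagents that add atoms: methylzinc chloride, C[Zn]Cl
Why: Negishi cross-coupling of the alkenyl triflate places on C4 the methyl carbon that later becomes the exocyclic methylene carbon; no stereocentre is touched.

Step 3
Reactants: 6 racemic trisubstituted alkene
Product: 7 racemic ethyl (1S*,2S*)-2-[3-(tert-butyldimethylsilyloxy)propyl]-2,4-dimethyl-5-oxocyclohex-3-ene-1-carboxylate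
Conditions: Pd(OH)2/C (cat.), t-BuOOH, K2CO3, CH2Cl2, 0 → 20 °C
Reagents that add atoms: tert-butyl hydroperoxide, CC(C)(C)OO
Why: Catalytic allylic C–H oxidation should take place at C5, the only allylic ring methylene (C2 is quaternary), giving the 2-methyl enone without touching the stereocentres.

Step 4
Reactants: 7 racemic enone
Product: 8 ethyl (1S,2S,5R)-2-[3-(tert-butyldimethylsilyloxy)propyl]-5-hydroxy-2,4-dimethylcyclohex-3-ene-1-carboxylate
Conditions: (S)-2-methyl-CBS-oxazaborolidine (20 mol %), catecholborane, toluene, −78 °C; chromatographic separation of the two diastereomeric alcohols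
Reagents that add atoms: none
Why: In this CBS reduction the oxazaborolidine should deliver hydride to the same carbonyl face of both enantiomers of 7, so they become separable (5R) diastereomers, and the one with hydroxyl cis to the ester is the wanted (1S,2S) series.

Step 5
Reactants: 8 allylic alcohol
Product: 9 ethyl (1S,6S)-6-[3-(tert-butyldimethylsilyloxy)propyl]-4,6-dimethylcyclohexa-2,4-diene-1-carboxylate
Conditions: bis[α,α-bis(trifluoromethyl)benzyloxy]diphenylsulfurane, CH2Cl2, 0 → 20 °C
Reagents that add atoms: none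
Why: Dehydration through the alkoxysulfurane (E2-type elimination) can only use the β-hydrogens on C6, so the conjugated homoannular diene should form under non-basic conditions that leave the C1 and C2 stereocentres intact.

Step 6
Reactants: 9 cyclohexadiene ester; 10 phenyl vinyl sulfone
Product: 11 ethyl 3-[3-(tert-butyldimethylsilyloxy)propyl]-3,5-dimethyl-7-(phenylsulfonyl)bicyclo[2.2.2]oct-5-ene-2-carboxylate (ester and 3-methyl syn to C5=C6; sulfone epimers)
Conditions: 10 (3 equiv), toluene, 2,6-di-tert-butyl-4-methylphenol (trace), 110 °C, sealed tube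
Reagents that add atoms: none
Why: A thermal concerted [4π+2π] cycloaddition joins C2 and C5 of the homoannular diene (the future C2 and C4a of the decalin) to the two vinyl carbons of the sulfone, which acts as an ethylene equivalent because the sulfonyl group is reduced off in step 7. The closest known reaction type is the Diels–Alder reaction of cyclohexa-1,3-dienes with phenyl vinyl sulfone to give bicyclo[2.2.2]oct-2-enes. The new six-membered ring (ring B of the target) closes suprafacially on both partners in the normal Diels–Alder mode, and the diene C3=C4 bond becomes the etheno bridge. Both bridgehead stereocentres arise together and are fixed only by the diene face attacked: the dienophile should approach anti to the C1 ester and the pseudoaxial C6 methyl group, that is over the C1 hydrogen and past the pseudoequatorial side chain. This puts the ethano bridge syn to the side chain and leaves ester and methyl syn to the etheno bridge, as the later steps need. Only π-facial selectivity is required, since regiochemistry and endo/exo orientation of the sulfonyl group vanish when C7 becomes a methylene.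

Step 7
Reactants: 11 bicyclic sulfone
Product: 12 ethyl 3-[3-(tert-butyldimethylsilyloxy)propyl]-3,5-dimethylbicyclo[2.2.2]oct-5-ene-2-carboxylate (ester and 3-methyl syn to C5=C6)
Conditions: 6% Na(Hg), Na2HPO4, EtOH–THF, −20 °C
Reagents that add atoms: none
Why: Reductive desulfonylation by single-electron transfer from sodium amalgam should remove the phenylsulfonyl group without touching ester, alkene or silyl ether.

Step 8
Reactants: 12 bicyclic ester
Product: 13 ethyl 3-[3-(tert-butyldimethylsilyloxy)propyl]-2,3,5-trimethylbicyclo[2.2.2]oct-5-ene-2-carboxylate (both methyls on C2 and C3 syn to C5=C6; ester and side chain syn to C7–C8)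
Conditions: LiN(iPr)2, THF, −78 °C; MeI, N,N′-dimethylpropyleneurea, −78 → 0 °C
Reagents that add atoms: iodomethane, CI
Why: In this ester enolate alkylation the electrophile should enter on the face syn to the etheno bridge, because the inward hydrogens of the ethano bridge shield the other face, so the new C2 methyl ends cis to the C3 methyl and the ester turns toward the ethano bridge.

Step 9
Reactants: 13 methylated bicyclic ester
Product: 14 ethyl 3-acetyl-2-[3-(tert-butyldimethylsilyloxy)propyl]-6-formyl-1,2-dimethylcyclohexane-1-carboxylate (1-methyl, 2-methyl, 3-acetyl and 6-formyl all cis)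
Conditions: O3, CH2Cl2–MeOH, −78 °C; then Me2S
Reagents that add atoms: ozone, [O-][O+]=O
Why: Ozonolysis with reductive work-up cleaves the trisubstituted etheno bridge to the C3 acetyl and C6 formyl groups, which must be cis on the ring, and the neutral low-temperature conditions should avoid epimerisation next to the new carbonyls.

Step 10
Reactants: 14 keto aldehyde
Product: 16 ethyl 3-acetyl-2-[3-(tert-butyldimethylsilyloxy)propyl]-1,2,6-trimethylcyclohexane-1-carboxylate (three methyls and acetyl all cis), via tosylhydrazone 15 (not isolated)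
Conditions: TsNHNH2, THF, 20 °C; then catecholborane, CHCl3, 0 °C; then NaOAc·3H2O, 60 °C
Reagents that add atoms: none
Why: Aldehyde-selective tosylhydrazone formation, hydride reduction of the C=N bond and loss of sulfinate and N2 (reductive deoxygenation) should turn the formyl group into the C6 methyl group under mild conditions that neither epimerise C6 nor engage the hindered methyl ketone.

Step 11
Reactants: 16 methyl ketone
Product: 17 ethyl 2-[3-(tert-butyldimethylsilyloxy)propyl]-1,2,6-trimethyl-3-[1-(trifluoromethylsulfonyloxy)ethenyl]cyclohexane-1-carboxylate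
Conditions: KN(SiMe3)2, THF, −78 °C; then PhNTf2
Reagents that add atoms: N-phenylbis(trifluoromethanesulfonimide), O=S(=O)(N(c1ccccc1)S(=O)(=O)C(F)(F)F)C(F)(F)F
Why: Kinetic deprotonation at the methyl group of the ketone at −78 °C and O-triflation should give the terminal enol triflate without disturbing the α-stereocentre on the ring.

Step 12
Reactants: 17 enol triflate silyl ether
Product: 18 ethyl 2-(3-bromopropyl)-1,2,6-trimethyl-3-[1-(trifluoromethylsulfonyloxy)ethenyl]cyclohexane-1-carboxylate
Conditions: Ph3PBr2, CH2Cl2, 0 → 20 °C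
Reagents that add atoms: dibromotriphenylphosphorane, BrP(Br)(c1ccccc1)(c1ccccc1)c1ccccc1
Why: Dibromotriphenylphosphorane converts primary silyl ethers directly into bromides (silyl transfer to bromide, then SN2 on the alkoxyphosphonium ion), which should leave the enol triflate and the ester alone.

Step 13
Reactants: 18 bromo enol triflate
Product: 20 ethyl (1R,2S,4aS,8aS)-1,2,8a-trimethyl-5-methylidenedecahydronaphthalene-1-carboxylate, via alkylzinc bromide 19 (not isolated)
Conditions: Zn dust, I2 (5 mol %), N,N-dimethylacetamide, 70 °C; then Pd(OAc)2 (5 mol %), SPhos (10 mol %), THF, 60 °C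
Reagents that add atoms: none
Why: Zinc insertion into the primary C–Br bond followed by intramolecular Negishi coupling with the alkenyl triflate should close ring A and deliver the exocyclic methylene directly, the trans ring fusion following from the fixed configurations at C4a and C8a.

Step 14
Reactants: 20 decalin ester
Product: 21 (1R,2S,4aS,8aS)-1,2,8a-trimethyl-5-methylidenedecahydronaphthalene-1-carbaldehyde
Conditions: (i-Bu)2AlH, CH2Cl2, −78 °C; aq. potassium sodium tartrate
Reagents that add atoms: none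
Why: Low-temperature hydride reduction of the hindered ester should stop at the tetrahedral aluminium hemiacetal and release the aldehyde on work-up.

Step 15
Reactants: 21 decalin aldehyde; 22 1,2,4,5-tetramethoxybenzene
Product: 25 O-{(2,3,5,6-tetramethoxyphenyl)[(1R,2S,4aS,8aS)-1,2,8a-trimethyl-5-methylidenedecahydronaphthalen-1-yl]methyl} S-methyl carbonodithioate (carbinol epimers), via aryllithium 23 (not isolated), via lithium alkoxide 24 (not isolated)
Conditions: 22, n-BuLi, THF, 0 °C; then 21, −78 → 0 °C; then CS2, 0 °C; then MeI, 20 °C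
Reagents that add atoms: carbon disulfide, S=C=S; iodomethane, CI
Why: Directed ortho-lithiation of the arene, 1,2-addition of the aryllithium to the non-enolisable aldehyde and in situ xanthate formation from the alkoxide; the new carbinol centre does not matter because it is removed in step 16.

Step 16
Reactants: 25 benzylic xanthate
Product: 26 (1R,2S,4aS,8aS)-1,2,8a-trimethyl-5-methylidene-1-[(2,3,5,6-tetramethoxyphenyl)methyl]decahydronaphthalene
Conditions: Bu3SnH, azobisisobutyronitrile (cat.), toluene, 100 °C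
Reagents that add atoms: none
Why: Barton–McCombie radical deoxygenation gives the benzylic methylene without acid, so the exocyclic alkene should be spared.

Step 17
Reactants: 26 tetramethoxyarene
Product: 27 2,5-dimethoxy-3-{[(1R,2S,4aS,8aS)-1,2,8a-trimethyl-5-methylidenedecahydronaphthalen-1-yl]methyl}cyclohexa-2,5-diene-1,4-dione
Conditions: (NH4)2Ce(NO3)6, MeCN–H2O, 0 °C
Reagents that add atoms: water, O
Why: Oxidative demethylation of a para-dimethoxy pair should give the 2,5-dimethoxy-1,4-benzoquinone, and the two possible para pairs are equivalent by symmetry.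

Step 18
Reactants: 27 dimethoxyquinone
Product: 28 2-hydroxy-5-methoxy-3-{[(1R,2S,4aS,8aS)-1,2,8a-trimethyl-5-methylidenedecahydronaphthalen-1-yl]methyl}cyclohexa-2,5-diene-1,4-dione (target)
Conditions: dilute aq. HClO4, THF, 0 → 20 °C, short contact
Reagents that add atoms: water, O
Why: Acid-mediated hydrolysis of a vinylogous ester, which in 3-alkyl-2,5-dimethoxybenzoquinones should take the methoxy group next to the alkyl substituent, while short contact at low temperature should spare the exocyclic alkene.

**Compound list**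

1 | ethyl 2-methyl-4-oxocyclohex-2-ene-1-carboxylate (Hagemann's ester, racemic) | CCOC(=O)C1CCC(=O)C=C1C | starting material
2 | (3-bromopropoxy)(tert-butyl)dimethylsilane | BrCCCO[Si](C)(C)C(C)(C)C | starting material
3 | [3-(tert-butyldimethylsilyloxy)propyl]magnesium bromide | Br[Mg]CCCO[Si](C)(C)C(C)(C)C | intermediate
4 | racemic bromomagnesium enolate of ethyl 2-[3-(tert-butyldimethylsilyloxy)propyl]-2-methyl-4-oxocyclohexane-1-carboxylate (side chain trans to ester) | CCOC(=O)[C@H]1CCC(O[Mg]Br)=C[C@]1(C)CCCO[Si](C)(C)C(C)(C)C.CCOC(=O)[C@@H]1CCC(O[Mg]Br)=C[C@@]1(C)CCCO[Si](C)(C)C(C)(C)C | intermediate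
5 | racemic ethyl (1S*,2S*)-2-[3-(tert-butyldimethylsilyloxy)propyl]-2-methyl-4-(trifluoromethylsulfonyloxy)cyclohex-3-ene-1-carboxylate | CCOC(=O)[C@H]1CCC(OS(=O)(=O)C(F)(F)F)=C[C@]1(C)CCCO[Si](C)(C)C(C)(C)C.CCOC(=O)[C@@H]1CCC(OS(=O)(=O)C(F)(F)F)=C[C@@]1(C)CCCO[Si](C)(C)C(C)(C)C | intermediate
6 | racemic ethyl (1S*,2S*)-2-[3-(tert-butyldimethylsilyloxy)propyl]-2,4-dimethylcyclohex-3-ene-1-carboxylate | CCOC(=O)[C@H]1CCC(C)=C[C@]1(C)CCCO[Si](C)(C)C(C)(C)C.CCOC(=O)[C@@H]1CCC(C)=C[C@@]1(C)CCCO[Si](C)(C)C(C)(C)C | intermediate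
7 | racemic ethyl (1S*,2S*)-2-[3-(tert-butyldimethylsilyloxy)propyl]-2,4-dimethyl-5-oxocyclohex-3-ene-1-carboxylate | CCOC(=O)[C@H]1CC(=O)C(C)=C[C@]1(C)CCCO[Si](C)(C)C(C)(C)C.CCOC(=O)[C@@H]1CC(=O)C(C)=C[C@@]1(C)CCCO[Si](C)(C)C(C)(C)C | intermediate
8 | ethyl (1S,2S,5R)-2-[3-(tert-butyldimethylsilyloxy)propyl]-5-hydroxy-2,4-dimethylcyclohex-3-ene-1-carboxylate (hydroxyl cis to ester) | CCOC(=O)[C@H]1C[C@@H](O)C(C)=C[C@]1(C)CCCO[Si](C)(C)C(C)(C)C | intermediate
9 | ethyl (1S,6S)-6-[3-(tert-butyldimethylsilyloxy)propyl]-4,6-dimethylcyclohexa-2,4-diene-1-carboxylate (ester cis to the 6-methyl) | CCOC(=O)[C@H]1C=CC(C)=C[C@]1(C)CCCO[Si](C)(C)C(C)(C)C | intermediate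
10 | phenyl vinyl sulfone | C=CS(=O)(=O)c1ccccc1 | starting material
11 | ethyl 3-[3-(tert-butyldimethylsilyloxy)propyl]-3,5-dimethyl-7-(phenylsulfonyl)bicyclo[2.2.2]oct-5-ene-2-carboxylate (ester and 3-methyl syn to C5=C6; sulfone epimers) | CCOC(=O)[C@H]1[C@H]2C=C(C)[C@H](CC2S(=O)(=O)c2ccccc2)[C@]1(C)CCCO[Si](C)(C)C(C)(C)C | intermediate
12 | ethyl 3-[3-(tert-butyldimethylsilyloxy)propyl]-3,5-dimethylbicyclo[2.2.2]oct-5-ene-2-carboxylate (ester and 3-methyl syn to C5=C6) | CCOC(=O)[C@H]1[C@H]2C=C(C)[C@H](CC2)[C@]1(C)CCCO[Si](C)(C)C(C)(C)C | intermediate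
13 | ethyl 3-[3-(tert-butyldimethylsilyloxy)propyl]-2,3,5-trimethylbicyclo[2.2.2]oct-5-ene-2-carboxylate (2- and 3-methyl syn to C5=C6) | CCOC(=O)[C@]1(C)[C@H]2C=C(C)[C@H](CC2)[C@]1(C)CCCO[Si](C)(C)C(C)(C)C | intermediate
14 | ethyl 3-acetyl-2-[3-(tert-butyldimethylsilyloxy)propyl]-6-formyl-1,2-dimethylcyclohexane-1-carboxylate (1-methyl, 2-methyl, 3-acetyl, 6-formyl all cis) | CCOC(=O)[C@]1(C)[C@@H](C=O)CC[C@@H](C(C)=O)[C@]1(C)CCCO[Si](C)(C)C(C)(C)C | intermediate
15 | 4-methylbenzenesulfonylhydrazone of the formyl group of 14 | CCOC(=O)[C@]1(C)[C@@H](C=NNS(=O)(=O)c2ccc(C)cc2)CC[C@@H](C(C)=O)[C@]1(C)CCCO[Si](C)(C)C(C)(C)C | intermediate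
16 | ethyl 3-acetyl-2-[3-(tert-butyldimethylsilyloxy)propyl]-1,2,6-trimethylcyclohexane-1-carboxylate (three methyls and acetyl all cis) | CCOC(=O)[C@]1(C)[C@@H](C)CC[C@@H](C(C)=O)[C@]1(C)CCCO[Si](C)(C)C(C)(C)C | intermediate
17 | ethyl 2-[3-(tert-butyldimethylsilyloxy)propyl]-1,2,6-trimethyl-3-[1-(trifluoromethylsulfonyloxy)ethenyl]cyclohexane-1-carboxylate | CCOC(=O)[C@]1(C)[C@@H](C)CC[C@@H](C(=C)OS(=O)(=O)C(F)(F)F)[C@]1(C)CCCO[Si](C)(C)C(C)(C)C | intermediate
18 | ethyl 2-(3-bromopropyl)-1,2,6-trimethyl-3-[1-(trifluoromethylsulfonyloxy)ethenyl]cyclohexane-1-carboxylate | CCOC(=O)[C@]1(C)[C@@H](C)CC[C@@H](C(=C)OS(=O)(=O)C(F)(F)F)[C@]1(C)CCCBr | intermediate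
19 | alkylzinc bromide from 18 | CCOC(=O)[C@]1(C)[C@@H](C)CC[C@@H](C(=C)OS(=O)(=O)C(F)(F)F)[C@]1(C)CCC[Zn]Br | intermediate
20 | ethyl (1R,2S,4aS,8aS)-1,2,8a-trimethyl-5-methylidenedecahydronaphthalene-1-carboxylate | C=C1CCC[C@@]2(C)[C@H]1CC[C@H](C)[C@@]2(C)C(=O)OCC | intermediate
21 | (1R,2S,4aS,8aS)-1,2,8a-trimethyl-5-methylidenedecahydronaphthalene-1-carbaldehyde | C=C1CCC[C@@]2(C)[C@H]1CC[C@H](C)[C@@]2(C)C=O | intermediate
22 | 1,2,4,5-tetramethoxybenzene | COc1cc(OC)c(OC)cc1OC | starting material
23 | 2,3,5,6-tetramethoxyphenyllithium | [Li]c1c(OC)c(OC)cc(OC)c1OC | intermediate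
24 | lithium alkoxide from 21 and 23 | C=C1CCC[C@@]2(C)[C@H]1CC[C@H](C)[C@@]2(C)C(O[Li])c1c(OC)c(OC)cc(OC)c1OC | intermediate
25 | O-{(2,3,5,6-tetramethoxyphenyl)[(1R,2S,4aS,8aS)-1,2,8a-trimethyl-5-methylidenedecahydronaphthalen-1-yl]methyl} S-methyl carbonodithioate | C=C1CCC[C@@]2(C)[C@H]1CC[C@H](C)[C@@]2(C)C(OC(=S)SC)c1c(OC)c(OC)cc(OC)c1OC | intermediate
26 | (1R,2S,4aS,8aS)-1,2,8a-trimethyl-5-methylidene-1-[(2,3,5,6-tetramethoxyphenyl)methyl]decahydronaphthalene | C=C1CCC[C@@]2(C)[C@H]1CC[C@H](C)[C@@]2(C)Cc1c(OC)c(OC)cc(OC)c1OC | intermediate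
27 | 2,5-dimethoxy-3-{[(1R,2S,4aS,8aS)-1,2,8a-trimethyl-5-methylidenedecahydronaphthalen-1-yl]methyl}cyclohexa-2,5-diene-1,4-dione | C=C1CCC[C@@]2(C)[C@H]1CC[C@H](C)[C@@]2(C)CC1=C(OC)C(=O)C=C(OC)C1=O | intermediate
28 | 2-hydroxy-5-methoxy-3-{[(1R,2S,4aS,8aS)-1,2,8a-trimethyl-5-methylidenedecahydronaphthalen-1-yl]methyl}cyclohexa-2,5-diene-1,4-dione | C=C1CCC[C@@]2(C)[C@H]1CC[C@H](C)[C@@]2(C)CC1=C(O)C(=O)C=C(OC)C1=O | target

**Step count and risks**

Total step count: 18. Longest linear sequence: 18 steps (from 1; compounds 2, 10 and 22 enter as bought).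

The three steps most likely to fail:

1. Step 6 (key cycloaddition). What may go wrong: erosion of π-facial selectivity, and thermal isomerisation of diene 9 during the long heating (epimerisation at C1, or a [1,5]-hydrogen shift that pulls the diene into conjugation with the ester). Fallback, setting out from 9: the two-carbon unit would be brought in with acrolein under Lewis-acid activation (MeAlCl2, CH2Cl2, −78 °C), far below the temperature at which 9 can isomerise. This should give ethyl 3-[3-(tert-butyldimethylsilyloxy)propyl]-7-formyl-3,5-dimethylbicyclo[2.2.2]oct-5-ene-2-carboxylate F1. Stoichiometric decarbonylation of F1 with RhCl(PPh3)3 (toluene, 110 °C) would come back to the route at 12.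

2. Step 13 (closure of ring A). What may go wrong: protodezincation or β-hydride elimination outrunning ring closure, because the cyclising conformer must hold the ester axial and two methyl groups 1,3-diaxial. Fallback, setting out from 17: elimination of triflate with LiN(iPr)2 (THF, −78 °C) would give the terminal alkyne ethyl 2-[3-(tert-butyldimethylsilyloxy)propyl]-3-ethynyl-1,2,6-trimethylcyclohexane-1-carboxylate F2. Ph3PBr2 would turn its silyl ether into the bromide ethyl 2-(3-bromopropyl)-3-ethynyl-1,2,6-trimethylcyclohexane-1-carboxylate F3. A tin-hydride-mediated 6-exo-dig radical cyclisation of F3 (Bu3SnH, azobisisobutyronitrile, benzene, 80 °C, slow addition) would then close ring A with the exocyclic methylene and come back to the route at 20.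

3. Step 8 (methylation in the bicycle). What may go wrong: incomplete enolisation of the hindered ester, whose α-carbon lies between a quaternary carbon and a bridgehead, with self-condensation taking over. Fallback, setting out from 12: (i-Bu)2AlH (CH2Cl2, −78 °C) would give 3-[3-(tert-butyldimethylsilyloxy)propyl]-3,5-dimethylbicyclo[2.2.2]oct-5-ene-2-carbaldehyde F4. Its smaller and more acidic potassium enolate (KOt-Bu, THF, 0 °C) would be C-methylated with MeI from the face of the etheno bridge to give 3-[3-(tert-butyldimethylsilyloxy)propyl]-2,3,5-trimethylbicyclo[2.2.2]oct-5-ene-2-carbaldehyde F5. Oxidation with NaClO2 (NaH2PO4, 2-methylbut-2-ene, t-BuOH–H2O) would give 3-[3-(tert-butyldimethylsilyloxy)propyl]-2,3,5-trimethylbicyclo[2.2.2]oct-5-ene-2-carboxylic acid F6, and EtI with K2CO3 (DMF) would come back to the route at 13.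

Further compounds
F1 | step 6 | ethyl 3-[3-(tert-butyldimethylsilyloxy)propyl]-7-formyl-3,5-dimethylbicyclo[2.2.2]oct-5-ene-2-carboxylate | CCOC(=O)[C@H]1[C@H]2C=C(C)[C@H](CC2C=O)[C@]1(C)CCCO[Si](C)(C)C(C)(C)C
F2 | step 13 | ethyl 2-[3-(tert-butyldimethylsilyloxy)propyl]-3-ethynyl-1,2,6-trimethylcyclohexane-1-carboxylate | CCOC(=O)[C@]1(C)[C@@H](C)CC[C@@H](C#C)[C@]1(C)CCCO[Si](C)(C)C(C)(C)C
F3 | step 13 | ethyl 2-(3-bromopropyl)-3-ethynyl-1,2,6-trimethylcyclohexane-1-carboxylate | CCOC(=O)[C@]1(C)[C@@H](C)CC[C@@H](C#C)[C@]1(C)CCCBr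
F4 | step 8 | 3-[3-(tert-butyldimethylsilyloxy)propyl]-3,5-dimethylbicyclo[2.2.2]oct-5-ene-2-carbaldehyde | O=C[C@H]1[C@H]2C=C(C)[C@H](CC2)[C@]1(C)CCCO[Si](C)(C)C(C)(C)C
F5 | step 8 | 3-[3-(tert-butyldimethylsilyloxy)propyl]-2,3,5-trimethylbicyclo[2.2.2]oct-5-ene-2-carbaldehyde | O=C[C@]1(C)[C@H]2C=C(C)[C@H](CC2)[C@]1(C)CCCO[Si](C)(C)C(C)(C)C
F6 | step 8 | 3-[3-(tert-butyldimethylsilyloxy)propyl]-2,3,5-trimethylbicyclo[2.2.2]oct-5-ene-2-carboxylic acid | OC(=O)[C@]1(C)[C@H]2C=C(C)[C@H](CC2)[C@]1(C)CCCO[Si](C)(C)C(C)(C)C
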